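**Plan**
Locants used in the text: C1 = ring C=O, C2 = CBr, C3 = ring CH, C4 = carbinol carbon, C5 = ring carbon carrying exocyclic C6; side chain C6–C10 (systematic names keep their own locants).
Cuts, in order: O–Si at C4; C6–C7 (enol triflate + (E)-butenylboronate); ring bond C1–C5 (reverse 1,2-acyl shift, returning C6 to a six-membered 5,6-epoxycyclohex-2-enone); C2–Br; the epoxide C–O bonds; C4–O (phenol dearomatisation); aryl–CH2.
Forward: the ester chain is joined to 4-iodophenol, the arene supplies C1–C6, the cyclopentenone ring arises only in step 6 by ring contraction, and the butenyl unit C7–C10 is joined last.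
Enabling feature: exocyclic C6 sits on C5 between C1 and C4, so C1(=O)–C5=C6 is a masked 2-formyl ketone beside the oxygenated C4. This is the pattern left when C6, the α-carbon of a 4-oxy-5,6-epoxycyclohexenone, is pushed out of the ring as C1 migrates from C6 to C5.
Stereochemistry: C4 (S), the only stereocentre, is set by a catalyst-controlled epoxidation that selects one of the two enantiotopic enone double bonds of the prochiral quinol silyl ether; the epoxide centres are consumed in step 6. The 5Z geometry comes from the chelated enol and its triflate through a stereoretentive coupling; the 7E bond comes with the boronate.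

Key step: step 6

Remark (assumption): the quinidine-derived primary amine in step 4 is assumed to induce the sense that leads to the (1S,2S,6R)-epoxide 7; if the opposite sense is found, the quinine-derived pseudo-enantiomer is used with no other change.

**Route**

Step 1
Reactants: 1 4-iodophenol; 2 methyl oct-7-enoate
Product: 4 methyl 8-(4-hydroxyphenyl)octanoate, via alkyl-9-BBN borane 3 (not isolated)
Conditions: 2, 9-BBN, THF, 0 °C → rt; then 1, PdCl2(dppf)·CH2Cl2 (cat.), aq K3PO4, DMF, 50 °C
Reagents that add atoms: 9-borabicyclo[3.3.1]nonane (9-BBN), B1C2CCCC1CCC2 (its boron cage is carried in 3 only; 4 keeps one hydrogen from it)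
Why: 9-BBN hydroborates the terminal alkene anti-Markovnikov without reducing the ester, and the primary B-alkyl group is then transferred to the aryl iodide in a B-alkyl Suzuki–Miyaura coupling, the phenol being carried as its phenoxide under the phosphate base.

Step 2
Reactants: 4 methyl 8-(4-hydroxyphenyl)octanoate
Product: 5 methyl 8-(1-hydroxy-4-oxocyclohexa-2,5-dien-1-yl)octanoate
Conditions: PhI(OAc)2, MeCN/H2O (3:1), 0 °C
Reagents that add atoms: water, O
Why: Iodine(III) oxidative dearomatisation, in which the aryloxy-iodane is attacked by water at the alkyl-bearing para carbon to give the achiral (Cs-symmetric) p-quinol.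

Step 3
Reactants: 5 methyl 8-(1-hydroxy-4-oxocyclohexa-2,5-dien-1-yl)octanoate
Product: 6 methyl 8-[4-oxo-1-(triethylsilyloxy)cyclohexa-2,5-dien-1-yl]octanoate
Conditions: Et3SiOTf, 2,6-lutidine, CH2Cl2, −78 → 0 °C
Reagents that add atoms: triethylsilyl trifluoromethanesulfonate, CC[Si](CC)(CC)OS(=O)(=O)C(F)(F)F
Why: Silyl triflate with a hindered pyridine base silylates even a tertiary carbinol, and the triethylsilyl ether is chosen to tolerate BF3·OEt2 at low temperature yet leave with buffered HF at the end.

Step 4
Reactants: 6 methyl 8-[4-oxo-1-(triethylsilyloxy)cyclohexa-2,5-dien-1-yl]octanoate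
Product: 7 methyl 8-[(1S,2S,6R)-5-oxo-2-(triethylsilyloxy)-7-oxabicyclo[4.1.0]hept-3-en-2-yl]octanoate (epoxide anti to OSiEt3)
Conditions: 9-amino-9-deoxy-epi-quinidine (10 mol%), CF3CO2H (20 mol%), 50% aq H2O2 (1.2 equiv), 1,4-dioxane, 30 °C; syn-epoxide removed by chromatography
Reagents that add atoms: hydrogen peroxide, OO
Why: Proposed new method: the primary amine condenses with the dienone to an iminium ion, its protonated quinuclidine guides H2O2 to one β-carbon and the enamine so formed closes the epoxide (an iminium-mediated Weitz–Scheffer sequence), so the catalyst fixes the absolute configuration of both epoxide carbons while the preference for attack anti to the bulky OSiEt3 group decides which of the two enantiotopic double bonds reacts and thereby sets C4 as S; the closest known reaction type is the cinchona-primary-amine-salt-catalysed epoxidation of cyclohex-2-enones (4,4-disubstituted ones included) with aqueous H2O2, which has not been used to desymmetrise a 4-silyloxycyclohexa-2,5-dienone, and the syn-epoxide, which would carry the opposite C4 configuration, is a diastereomer and is removed by chromatography.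

Step 5
Reactants: 7 methyl 8-[(1S,2S,6R)-5-oxo-2-(triethylsilyloxy)-7-oxabicyclo[4.1.0]hept-3-en-2-yl]octanoate
Product: 9 methyl 8-[(1S,2S,6R)-4-bromo-5-oxo-2-(triethylsilyloxy)-7-oxabicyclo[4.1.0]hept-3-en-2-yl]octanoate, via trans-dibromide 8 (not isolated)
Conditions: Br2, CH2Cl2, −20 → 0 °C; then Et3N, 0 °C
Reagents that add atoms: bromine, BrBr
Why: Addition–elimination α-bromination of an enone, in which bromine adds across the remaining C2=C3 bond and triethylamine removes the acidic C2–H with loss of the C3 bromide, under non-acidic conditions that leave the epoxide, silyl ether, ester and all stereocentres untouched.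

Step 6
Reactants: 9 methyl 8-[(1S,2S,6R)-4-bromo-5-oxo-2-(triethylsilyloxy)-7-oxabicyclo[4.1.0]hept-3-en-2-yl]octanoate
Product: 11 methyl 8-[(1S,5Z)-3-bromo-5-(hydroxymethylidene)-4-oxo-1-(triethylsilyloxy)cyclopent-2-en-1-yl]octanoate, via 5-formyl ketone 10 (not isolated)
Conditions: BF3·OEt2 (1.1 equiv), CH2Cl2, −78 → −30 °C; pH 7 phosphate buffer
Reagents that add atoms: none
Why: BF3 binds the epoxide oxygen and the C5–O bond (β to the ketone, next to C4) ionises rather than the C6–O bond, because positive charge at C6 would sit α to the carbonyl; as it breaks, the acyl carbon C1 shifts from C6 to C5 with inversion at C5, C6 becomes a formyl carbon (10), and enolisation on buffered work-up gives the hydrogen-bonded hydroxymethylene ketone 11. The closest known reaction type is the BF3-mediated rearrangement of 2,3-epoxycyclohexanones to 2-formylcyclopentanones by 1,2-acyl migration. The cyclopentenone ring is not closed by cyclisation: it arises by 6 → 5 ring contraction, the new ring bond C1–C5 forming as C1–C6 breaks. No stereocentre remains to be controlled, since C4 is a spectator, both epoxide centres are consumed, the transient C5 centre of 10 is erased on enolisation and the Z enol geometry is held by the O–H···O=C1 hydrogen bond. The step needs acyl migration to outrun hydride migration from C6 (leading to a diosphenol) and a semipinacol shift from C4: the acyl group is the better migrating group in this rearrangement, and with the epoxide anti to OSiEt3 the alkyl chain on C4 lies syn to the breaking C5–O bond, so no carbon substituent of C4 is anti-periplanar to it. Low temperature and a buffered quench are chosen to keep the triethylsilyl ether and the ester intact.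

Step 7
Reactants: 11 methyl 8-[(1S,5Z)-3-bromo-5-(hydroxymethylidene)-4-oxo-1-(triethylsilyloxy)cyclopent-2-en-1-yl]octanoate
Product: 12 methyl 8-[(1S,5Z)-3-bromo-4-oxo-1-(triethylsilyloxy)-5-{[(trifluoromethanesulfonyl)oxy]methylidene}cyclopent-2-en-1-yl]octanoate
Conditions: LiOTf, Et3N, Tf2O, CH2Cl2, −78 → −20 °C; used after rapid filtration through silica
Reagents that add atoms: trifluoromethanesulfonic anhydride, O=S(=O)(OS(=O)(=O)C(F)(F)F)C(F)(F)F
Why: Triflation of the enolate of a 2-formyl ketone takes place at the formyl-derived oxygen, and lithium chelation between the two oxygens (the LiOTf/amine protocol known for Z-enol triflates of 1,3-dicarbonyl compounds) holds the U-shaped enolate so that OTf ends up syn to the C1 carbonyl (5Z).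

Step 8
Reactants: 12 methyl 8-[(1S,5Z)-3-bromo-4-oxo-1-(triethylsilyloxy)-5-{[(trifluoromethanesulfonyl)oxy]methylidene}cyclopent-2-en-1-yl]octanoate; 13 2-[(1E)-but-1-en-1-yl]-4,4,5,5-tetramethyl-1,3,2-dioxaborolane
Product: 14 methyl 8-[(1S,5Z)-3-bromo-4-oxo-5-[(2E)-pent-2-en-1-ylidene]-1-(triethylsilyloxy)cyclopent-2-en-1-yl]octanoate
Conditions: PdCl2(dppf)·CH2Cl2 (5 mol%), K3PO4, degassed THF/H2O (10:1), 20 °C, light excluded
Reagents that add atoms: none
Why: Suzuki–Miyaura coupling in which the vinylogous acyl triflate (β-triflyloxy enone) should undergo oxidative addition at room temperature much faster than the α-bromoenone C2–Br bond, and both partners react with retention, so the new C6–C7 bond places the chain syn to C1=O (5Z) and keeps the 7E geometry of the boronate.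

Step 9
Reactants: 14 methyl 8-[(1S,5Z)-3-bromo-4-oxo-5-[(2E)-pent-2-en-1-ylidene]-1-(triethylsilyloxy)cyclopent-2-en-1-yl]octanoate
Product: 15 methyl 8-[(1S,5Z)-3-bromo-1-hydroxy-4-oxo-5-[(2E)-pent-2-en-1-ylidene]cyclopent-2-en-1-yl]octanoate
Conditions: HF·pyridine, pyridine/THF, 0 °C → rt, light excluded
Reagents that add atoms: none
Why: Fluoride-driven Si–O cleavage by pyridine-buffered HF, conditions that are neither basic nor strongly nucleophilic and so should spare the cross-conjugated bromodienone, its double-bond geometry and the methyl ester, while the tertiary alcohol cannot ionise because a cation at C4 would be a carbonyl-conjugated cyclopentadienyl-type cation.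

**Compound list**
1 | 4-iodophenol | Oc1ccc(I)cc1 | starting material
2 | methyl oct-7-enoate | C=CCCCCCC(=O)OC | starting material
3 | methyl 8-(9-borabicyclo[3.3.1]nonan-9-yl)octanoate | COC(=O)CCCCCCCB1C2CCCC1CCC2 | intermediate (not isolated)
4 | methyl 8-(4-hydroxyphenyl)octanoate | COC(=O)CCCCCCCc1ccc(O)cc1 | intermediate
5 | methyl 8-(1-hydroxy-4-oxocyclohexa-2,5-dien-1-yl)octanoate | COC(=O)CCCCCCCC1(O)C=CC(=O)C=C1 | intermediate
6 | methyl 8-[4-oxo-1-(triethylsilyloxy)cyclohexa-2,5-dien-1-yl]octanoate | COC(=O)CCCCCCCC1(O[Si](CC)(CC)CC)C=CC(=O)C=C1 | intermediate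
7 | methyl 8-[(1S,2S,6R)-5-oxo-2-(triethylsilyloxy)-7-oxabicyclo[4.1.0]hept-3-en-2-yl]octanoate (epoxide anti to OSiEt3) | C1=C[C@@]([C@H]2O[C@H]2C1=O)(O[Si](CC)(CC)CC)CCCCCCCC(=O)OC | intermediate
8 | methyl 8-[(1S,2R,6R)-3,4-dibromo-5-oxo-2-(triethylsilyloxy)-7-oxabicyclo[4.1.0]heptan-2-yl]octanoate (trans-dibromide, configuration at C-3 and C-4 not assigned) | BrC1C(Br)[C@@]([C@H]2O[C@H]2C1=O)(O[Si](CC)(CC)CC)CCCCCCCC(=O)OC | intermediate (not isolated)
9 | methyl 8-[(1S,2S,6R)-4-bromo-5-oxo-2-(triethylsilyloxy)-7-oxabicyclo[4.1.0]hept-3-en-2-yl]octanoate (epoxide anti to OSiEt3) | BrC1=C[C@@]([C@H]2O[C@H]2C1=O)(O[Si](CC)(CC)CC)CCCCCCCC(=O)OC | intermediate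
10 | methyl 8-[(1R,5S)-3-bromo-5-formyl-4-oxo-1-(triethylsilyloxy)cyclopent-2-en-1-yl]octanoate (formyl trans to OSiEt3) | O=C[C@H]1C(=O)C(Br)=C[C@@]1(O[Si](CC)(CC)CC)CCCCCCCC(=O)OC | intermediate (not isolated)
11 | methyl 8-[(1S,5Z)-3-bromo-5-(hydroxymethylidene)-4-oxo-1-(triethylsilyloxy)cyclopent-2-en-1-yl]octanoate | O/C=C1\C(=O)C(Br)=C[C@@]1(O[Si](CC)(CC)CC)CCCCCCCC(=O)OC | intermediate
12 | methyl 8-[(1S,5Z)-3-bromo-4-oxo-1-(triethylsilyloxy)-5-{[(trifluoromethanesulfonyl)oxy]methylidene}cyclopent-2-en-1-yl]octanoate | FC(F)(F)S(=O)(=O)O/C=C1\C(=O)C(Br)=C[C@@]1(O[Si](CC)(CC)CC)CCCCCCCC(=O)OC | intermediate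
13 | 2-[(1E)-but-1-en-1-yl]-4,4,5,5-tetramethyl-1,3,2-dioxaborolane | CC/C=C/B1OC(C)(C)C(C)(C)O1 | starting material
14 | methyl 8-[(1S,5Z)-3-bromo-4-oxo-5-[(2E)-pent-2-en-1-ylidene]-1-(triethylsilyloxy)cyclopent-2-en-1-yl]octanoate | CC/C=C/C=C1\C(=O)C(Br)=C[C@@]1(O[Si](CC)(CC)CC)CCCCCCCC(=O)OC | intermediate
15 | methyl 8-[(1S,5Z)-3-bromo-1-hydroxy-4-oxo-5-[(2E)-pent-2-en-1-ylidene]cyclopent-2-en-1-yl]octanoate | CC/C=C/C=C1\C(=O)C(Br)=C[C@@]1(O)CCCCCCCC(=O)OC | target

**Count**
Total steps: 9. Longest linear sequence: 9 steps (from 4-iodophenol and methyl oct-7-enoate; the boronate enters in step 8).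

**Steps most likely to fail**

Step 4 (proposed new method). The catalyst may discriminate poorly between the two enantiotopic enone units. The anti/syn preference of the substrate may be weak, so that much material is diverted to the syn-epoxide. Iminium formation with the hindered cross-conjugated dienone may be slow. The silyl ether may be lost in the acidic aqueous medium, after which a free hydroxyl would steer the peroxide syn. A second epoxidation may also follow. Fallback with known chemistry: setting out from 6, a Weitz–Scheffer epoxidation without asymmetric induction (t-BuOOH, DBU, CH2Cl2, 0 °C) should again favour attack anti to OSiEt3 and give the racemic anti-epoxide, that is 7 together with its enantiomer methyl 8-[(1R,2R,6S)-5-oxo-2-(triethylsilyloxy)-7-oxabicyclo[4.1.0]hept-3-en-2-yl]octanoate F1. The two are separated by preparative chromatography on a polysaccharide-carbamate chiral stationary phase, and the route is rejoined at 7.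

Step 6. Ionisation of the C5–O bond is retarded by the neighbouring oxygenated C4, so hydride migration from C6 (then aromatisation with loss of silanol), migration of the ring vinyl carbon C3 from C4, or Lewis-acid desilylation may outrun the acyl shift. The bromine also makes the migrating acyl carbon more electron-poor. Fallback, with the contraction moved ahead of the bromination: setting out from 7, BF3·OEt2 (CH2Cl2, −78 °C) should give the formyl ketone methyl 8-[(1S,5S)-5-formyl-4-oxo-1-(triethylsilyloxy)cyclopent-2-en-1-yl]octanoate F2, which enolises to methyl 8-[(1S,5Z)-5-(hydroxymethylidene)-4-oxo-1-(triethylsilyloxy)cyclopent-2-en-1-yl]octanoate F3. Chelation-controlled triflation (LiOTf, Et3N, Tf2O) gives methyl 8-[(1S,5Z)-4-oxo-1-(triethylsilyloxy)-5-{[(trifluoromethanesulfonyl)oxy]methylidene}cyclopent-2-en-1-yl]octanoate F4. Bromine then adds to the ring enone bond, the triflyloxy-alkene being the more deactivated one, to give the trans-dibromide methyl 8-[(1R,5Z)-2,3-dibromo-4-oxo-1-(triethylsilyloxy)-5-{[(trifluoromethanesulfonyl)oxy]methylidene}cyclopentyl]octanoate F5. Triethylamine eliminates HBr and the route is rejoined at 12.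

Step 8. Oxidative addition may compete at the C2–Br bond, the β-palladated enone or the product dienone may isomerise from 5Z to 5E, and the vinylogous triflate may be hydrolysed by the aqueous base. Fallback without palladium, by aldol condensation: setting out from 11, retro-Claisen deformylation (K2CO3, MeOH, 0 °C) gives methyl 8-[(1R)-3-bromo-4-oxo-1-(triethylsilyloxy)cyclopent-2-en-1-yl]octanoate F6. Its lithium enolate (LiHMDS, THF, −78 °C) is added to (E)-pent-2-enal and quenched with acetic acid to give the aldol methyl 8-[(1R)-3-bromo-5-[(2E)-1-hydroxypent-2-en-1-yl]-4-oxo-1-(triethylsilyloxy)cyclopent-2-en-1-yl]octanoate F7 as a diastereomer mixture. Mesylation (MsCl, Et3N) gives methyl 8-[(1R)-3-bromo-5-[(2E)-1-(methanesulfonyloxy)pent-2-en-1-yl]-4-oxo-1-(triethylsilyloxy)cyclopent-2-en-1-yl]octanoate F8. Elimination with DBU should give 14 together with its 5E isomer methyl 8-[(1S,5E)-3-bromo-4-oxo-5-[(2E)-pent-2-en-1-ylidene]-1-(triethylsilyloxy)cyclopent-2-en-1-yl]octanoate F9. The isomers are separated, the 5E isomer can be re-equilibrated by irradiation, and the route is rejoined at 14.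

**Further compounds**
F1 | step 4 | methyl 8-[(1R,2R,6S)-5-oxo-2-(triethylsilyloxy)-7-oxabicyclo[4.1.0]hept-3-en-2-yl]octanoate | C1=C[C@]([C@@H]2O[C@@H]2C1=O)(O[Si](CC)(CC)CC)CCCCCCCC(=O)OC
F2 | step 6 | methyl 8-[(1S,5S)-5-formyl-4-oxo-1-(triethylsilyloxy)cyclopent-2-en-1-yl]octanoate | O=C[C@H]1C(=O)C=C[C@@]1(O[Si](CC)(CC)CC)CCCCCCCC(=O)OC
F3 | step 6 | methyl 8-[(1S,5Z)-5-(hydroxymethylidene)-4-oxo-1-(triethylsilyloxy)cyclopent-2-en-1-yl]octanoate | O/C=C1\C(=O)C=C[C@@]1(O[Si](CC)(CC)CC)CCCCCCCC(=O)OC
F4 | step 6 | methyl 8-[(1S,5Z)-4-oxo-1-(triethylsilyloxy)-5-{[(trifluoromethanesulfonyl)oxy]methylidene}cyclopent-2-en-1-yl]octanoate | FC(F)(F)S(=O)(=O)O/C=C1\C(=O)C=C[C@@]1(O[Si](CC)(CC)CC)CCCCCCCC(=O)OC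
F5 | step 6 | methyl 8-[(1R,5Z)-2,3-dibromo-4-oxo-1-(triethylsilyloxy)-5-{[(trifluoromethanesulfonyl)oxy]methylidene}cyclopentyl]octanoate (trans-dibromide, C-2 and C-3 not assigned) | FC(F)(F)S(=O)(=O)O/C=C1\C(=O)C(Br)C(Br)[C@@]1(O[Si](CC)(CC)CC)CCCCCCCC(=O)OC
F6 | step 8 | methyl 8-[(1R)-3-bromo-4-oxo-1-(triethylsilyloxy)cyclopent-2-en-1-yl]octanoate | C1C(=O)C(Br)=C[C@@]1(O[Si](CC)(CC)CC)CCCCCCCC(=O)OC
F7 | step 8 | methyl 8-[(1R)-3-bromo-5-[(2E)-1-hydroxypent-2-en-1-yl]-4-oxo-1-(triethylsilyloxy)cyclopent-2-en-1-yl]octanoate (diastereomer mixture at C-5 and the side-chain carbinol) | CC/C=C/C(O)C1C(=O)C(Br)=C[C@@]1(O[Si](CC)(CC)CC)CCCCCCCC(=O)OC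
F8 | step 8 | methyl 8-[(1R)-3-bromo-5-[(2E)-1-(methanesulfonyloxy)pent-2-en-1-yl]-4-oxo-1-(triethylsilyloxy)cyclopent-2-en-1-yl]octanoate (diastereomer mixture) | CC/C=C/C(OS(C)(=O)=O)C1C(=O)C(Br)=C[C@@]1(O[Si](CC)(CC)CC)CCCCCCCC(=O)OC
F9 | step 8 | methyl 8-[(1S,5E)-3-bromo-4-oxo-5-[(2E)-pent-2-en-1-ylidene]-1-(triethylsilyloxy)cyclopent-2-en-1-yl]octanoate | CC/C=C/C=C1/C(=O)C(Br)=C[C@@]1(O[Si](CC)(CC)CC)CCCCCCCC(=O)OC
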